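**Overview**

- Cuts: once the O-benzyl and N-formamidine protecting groups are removed, the first skeletal cut is the bond from imidazole C-4 to the CH2 of the 4-methoxybenzyl group (benzyl organometallic plus ring carbonyl, then reductive aromatization). The second is the bond from C-5 to the carbon of the 2-hydroxy-3,4-dimethoxybenzyl group (aldehyde condensation).
- Forward order: no ring is made. The five-membered ring is bought as creatinine, the C-5 arm is joined by Knoevenagel condensation, the amino group is capped, the C-4 arm is joined by 1,2-addition of a benzylcerium reagent, the ring is aromatized by ionic hydrogenation, and two deprotections finish.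
- Enabling feature: the N-methyl nitrogen N-1, the C-2 amino group, C-5 and C-4 of the 2-aminoimidazole coincide atom for atom with creatinine. Its C-4 carbonyl lies between the sp2 nitrogen N-3 and a C-5 blocked as the arylidene, so it is an acylamidine-type carbonyl with no α-hydrogen and can take up the benzyl carbon.
- Stereochemistry: the target has no stereocentre; the alkene geometry and the racemic carbinol carbon met on the way vanish on aromatization.

Key step: step 5

Assumption: the condensation product is drawn as the Z isomer (aryl syn to N-methyl); the E isomer or a mixture would serve equally, because the geometry is lost in step 6.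

**Route**

Step 1
Reactants: 1 2-hydroxy-3,4-dimethoxybenzaldehyde
Product: 2 2-(benzyloxy)-3,4-dimethoxybenzaldehyde
Conditions: BnBr, K2CO3, DMF, 60 °C
Reagents that add atoms: benzyl bromide, BrCc1ccccc1
Why: Williamson ether synthesis, in which the phenol next to the formyl group is deprotonated by K2CO3 and the phenoxide displaces bromide from benzyl bromide, the aldehyde being inert to these conditions.

Step 2
Reactants: 2 2-(benzyloxy)-3,4-dimethoxybenzaldehyde; 3 creatinine
Product: 4 (Z)-2-amino-5-[2-(benzyloxy)-3,4-dimethoxybenzylidene]-1-methyl-1,5-dihydro-4H-imidazol-4-one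
Conditions: NaOAc, AcOH, 120 °C
Reagents that add atoms: none
Why: Knoevenagel-type condensation, in which the C-5 methylene of creatinine (activated by the C-4 carbonyl) is enolized under acetate buffering, adds to the aldehyde and loses water to give the conjugated arylidene, while the acidic medium keeps the amino group protonated and out of the reaction.

Step 3
Reactants: 4 (Z)-2-amino-5-[2-(benzyloxy)-3,4-dimethoxybenzylidene]-1-methyl-1,5-dihydro-4H-imidazol-4-one
Product: 5 N'-{(Z)-5-[2-(benzyloxy)-3,4-dimethoxybenzylidene]-1-methyl-4-oxo-4,5-dihydro-1H-imidazol-2-yl}-N,N-dimethylformimidamide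
Conditions: Me2NCH(OMe)2, DMF, 80 °C
Reagents that add atoms: N,N-dimethylformamide dimethyl acetal, COC(OC)N(C)C
Why: Amidine formation by condensation of the exocyclic NH2 with the amide acetal (loss of two methanol), a standard masking of 2-amino azoles that removes both N–H protons; no acidic C–H is left at C-5 to compete.

Step 4
Reactants: 6 4-methoxybenzyl chloride
Product: 7 4-methoxybenzylmagnesium chloride
Conditions: Mg turnings (excess, I2-activated), THF, 0 °C, slow addition at high dilution
Reagents that add atoms: magnesium, [Mg]
Why: Grignard formation by insertion of magnesium into the benzylic C–Cl bond, with slow addition of the chloride to excess metal in cold dilute THF to hold back Wurtz homocoupling; the solution is titrated and used directly.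

Step 5
Reactants: 5 N'-{(Z)-5-[2-(benzyloxy)-3,4-dimethoxybenzylidene]-1-methyl-4-oxo-4,5-dihydro-1H-imidazol-2-yl}-N,N-dimethylformimidamide; 7 4-methoxybenzylmagnesium chloride
Product: 9 N'-{(Z)-5-[2-(benzyloxy)-3,4-dimethoxybenzylidene]-4-hydroxy-4-(4-methoxybenzyl)-1-methyl-4,5-dihydro-1H-imidazol-2-yl}-N,N-dimethylformimidamide (racemic carbinol), via 4-methoxybenzylcerium dichloride 8 (not isolated)
Conditions: anhydrous CeCl3 (3 equiv), 7 (3 equiv), THF, −78 °C, 1 h; then 5 in THF, −78 to −40 °C; cold aq. NaHCO3 quench
Reagents that add atoms: none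
Why: Proposed new method: the Grignard reagent 7 is transmetalated with CeCl3 to the weakly basic, oxophilic benzylcerium 8, which binds the C-4 carbonyl oxygen of 5 and delivers the 4-methoxybenzyl carbon to C-4 in a 1,2-addition, the cerium alkoxide persisting as a tetrahedral species until the cold quench releases carbinol 9; the closest known reaction type is the CeCl3-mediated addition of Grignard reagents to hindered, enolizable or cross-conjugated ketones and vinylogous amide carbonyls, which has not been shown on the C-4 carbonyl of a 5-arylidene 2-aminoimidazol-4-one. The carbonyl should be reactive enough because the lone pair of N-3 lies in the ring plane and cannot give amide resonance, because the formamidine cap leaves no N–H that would form a deactivating anion, and because C-5 carries the arylidene and has no acidic hydrogen. No ring closes in this step; the only bond formed is the one from C-4 to the benzylic CH2. The new carbinol carbon C-4 is formed as a racemate with no controlling element and needs none, since it becomes sp2 in step 6. The selectivity required is 1,2-addition over 1,4-addition and over attack at the formamidine carbon: the hard trivalent cerium reagent prefers the carbonyl, the exocyclic carbon is the electron-rich terminus of an enamine fed by N-1 and by the alkoxy-substituted aryl ring, and the formamidine carbon is a poor electrophile at −78 °C.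

Step 6
Reactants: 9 N'-{(Z)-5-[2-(benzyloxy)-3,4-dimethoxybenzylidene]-4-hydroxy-4-(4-methoxybenzyl)-1-methyl-4,5-dihydro-1H-imidazol-2-yl}-N,N-dimethylformimidamide
Product: 10 N'-{5-[2-(benzyloxy)-3,4-dimethoxybenzyl]-4-(4-methoxybenzyl)-1-methyl-1H-imidazol-2-yl}-N,N-dimethylformimidamide
Conditions: Et3SiH (5 equiv) present first, then CF3CO2H, CH2Cl2, 0 °C to rt
Reagents that add atoms: none
Why: Ionic hydrogenation, in which CF3CO2H ionizes the tertiary allylic hydroxyl to a cation spread over C-4 and the exocyclic benzylic carbon (the same imidazol-5-yl(aryl)methyl cation that is reduced in the familiar silane deoxygenation of imidazolyl aryl carbinols) and Et3SiH gives hydride to the benzylic terminus, the only outcome that forms the aromatic imidazole directly, while any C-4 hydride adduct is a tautomer that would isomerize to the same product in the acid.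

Step 7
Reactants: 10 N'-{5-[2-(benzyloxy)-3,4-dimethoxybenzyl]-4-(4-methoxybenzyl)-1-methyl-1H-imidazol-2-yl}-N,N-dimethylformimidamide
Product: 11 5-[2-(benzyloxy)-3,4-dimethoxybenzyl]-4-(4-methoxybenzyl)-1-methyl-1H-imidazol-2-amine
Conditions: 2 M aq. HCl, MeOH, 60 °C; then aq. NaHCO3
Reagents that add atoms: none
Why: Acid hydrolysis of the N,N-dimethylformamidine (water adds to the protonated amidine carbon and N,N-dimethylformamide is lost), a standard amine deprotection that should leave the benzyl ether, the methyl ethers and the protonated 2-aminoimidazole untouched.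

Step 8
Reactants: 11 5-[2-(benzyloxy)-3,4-dimethoxybenzyl]-4-(4-methoxybenzyl)-1-methyl-1H-imidazol-2-amine
Product: 12 naamine C, 6-{[2-amino-4-(4-methoxybenzyl)-1-methyl-1H-imidazol-5-yl]methyl}-2,3-dimethoxyphenol
Conditions: H2 (1 atm), 10% Pd/C, MeOH, rt
Reagents that add atoms: none
Why: Catalytic hydrogenolysis of the benzyl aryl ether, which should release the phenol and toluene under conditions too mild to touch the imidazole ring or its two C-benzyl groups.

**Compound list**

1 | 2-hydroxy-3,4-dimethoxybenzaldehyde | COc1ccc(C=O)c(O)c1OC | starting material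
2 | 2-(benzyloxy)-3,4-dimethoxybenzaldehyde | COc1ccc(C=O)c(OCc2ccccc2)c1OC | intermediate
3 | creatinine (2-amino-1-methyl-1,5-dihydro-4H-imidazol-4-one) | CN1CC(=O)N=C1N | starting material
4 | (Z)-2-amino-5-[2-(benzyloxy)-3,4-dimethoxybenzylidene]-1-methyl-1,5-dihydro-4H-imidazol-4-one | CN1C(N)=NC(=O)/C1=C/c1ccc(OC)c(OC)c1OCc1ccccc1 | intermediate
5 | N'-{(Z)-5-[2-(benzyloxy)-3,4-dimethoxybenzylidene]-1-methyl-4-oxo-4,5-dihydro-1H-imidazol-2-yl}-N,N-dimethylformimidamide | CN1C(N=CN(C)C)=NC(=O)/C1=C/c1ccc(OC)c(OC)c1OCc1ccccc1 | intermediate
6 | 4-methoxybenzyl chloride | COc1ccc(CCl)cc1 | starting material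
7 | 4-methoxybenzylmagnesium chloride (THF solution) | COc1ccc(C[Mg]Cl)cc1 | intermediate
8 | 4-methoxybenzylcerium dichloride (not isolated) | COc1ccc(C[Ce](Cl)Cl)cc1 | intermediate
9 | N'-{(Z)-5-[2-(benzyloxy)-3,4-dimethoxybenzylidene]-4-hydroxy-4-(4-methoxybenzyl)-1-methyl-4,5-dihydro-1H-imidazol-2-yl}-N,N-dimethylformimidamide, racemic at C-4 | CN1C(N=CN(C)C)=NC(O)(Cc2ccc(OC)cc2)/C1=C/c1ccc(OC)c(OC)c1OCc1ccccc1 | intermediate
10 | N'-{5-[2-(benzyloxy)-3,4-dimethoxybenzyl]-4-(4-methoxybenzyl)-1-methyl-1H-imidazol-2-yl}-N,N-dimethylformimidamide | CN(C)C=Nc1nc(Cc2ccc(OC)cc2)c(Cc2ccc(OC)c(OC)c2OCc2ccccc2)n1C | intermediate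
11 | 5-[2-(benzyloxy)-3,4-dimethoxybenzyl]-4-(4-methoxybenzyl)-1-methyl-1H-imidazol-2-amine (O-benzyl naamine C) | COc1ccc(Cc2nc(N)n(C)c2Cc2ccc(OC)c(OC)c2OCc2ccccc2)cc1 | intermediate
12 | naamine C, 6-{[2-amino-4-(4-methoxybenzyl)-1-methyl-1H-imidazol-5-yl]methyl}-2,3-dimethoxyphenol | COc1ccc(Cc2nc(N)n(C)c2Cc2ccc(OC)c(OC)c2O)cc1 | target

**Count**

Total step count: 8.
Longest linear sequence: 7 steps (steps 1, 2, 3, 5, 6, 7, 8); step 4 prepares the side-arm reagent.

**Steps most likely to fail**

1. Step 5 (Proposed new method). What may go wrong: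
   - too little electrophilicity at the acylamidine carbonyl, so that 5 is returned;
   - conjugate addition at the arylidene carbon or attack at the formamidine carbon;
   - collapse of the tetrahedral cerium alkoxide by ring opening, followed by a second addition to the freed ketone.

   Fallback (known chemistry, sets out from 2 and comes back at 12): the ring carbonyl is given up as the electrophile, and both benzylic carbons are joined to a preformed imidazole by halogen–magnesium exchange. Bought 4,5-diiodo-1-methyl-1H-imidazole undergoes C-5-selective iodine–magnesium exchange with EtMgBr in THF, and the imidazol-5-ylmagnesium species adds to aldehyde 2 to give [2-(benzyloxy)-3,4-dimethoxyphenyl](4-iodo-1-methyl-1H-imidazol-5-yl)methanol F1. Deoxygenation with Et3SiH and CF3CO2H should give 5-[2-(benzyloxy)-3,4-dimethoxybenzyl]-4-iodo-1-methyl-1H-imidazole F2. A second exchange with EtMgBr and addition to 4-methoxybenzaldehyde should give {5-[2-(benzyloxy)-3,4-dimethoxybenzyl]-1-methyl-1H-imidazol-4-yl}(4-methoxyphenyl)methanol F3. A second Et3SiH/CF3CO2H deoxygenation should give 5-[2-(benzyloxy)-3,4-dimethoxybenzyl]-4-(4-methoxybenzyl)-1-methyl-1H-imidazole F4. Lithiation at C-2 (n-BuLi, THF, −78 °C) and trapping with tosyl azide should give 2-azido-5-[2-(benzyloxy)-3,4-dimethoxybenzyl]-4-(4-methoxybenzyl)-1-methyl-1H-imidazole F5. Hydrogenation of F5 over Pd/C should reduce the azide to the amine and cleave the benzyl ether in one operation, giving 12.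

2. Step 6. What may go wrong:
   - after ionization, Friedel–Crafts closure of the delocalized cation onto the anisyl ring (a six-membered ring, leading to a dihydronaphthimidazole) outruns hydride capture;
   - the azafulvenium-type cation oligomerizes;
   - the benzyl ether is partly lost in the acid.

   Fallback (sets out from 9 and comes back at 12): hydride capture of a cation is replaced by hydrogenation followed by dehydration. Hydrogen over Pd/C in MeOH should saturate the exocyclic alkene of 9 and cleave the benzyl ether, giving N'-[4-hydroxy-5-(2-hydroxy-3,4-dimethoxybenzyl)-4-(4-methoxybenzyl)-1-methyl-4,5-dihydro-1H-imidazol-2-yl]-N,N-dimethylformimidamide F6 as a mixture of diastereomers. Warming F6 in aqueous HCl and MeOH should eliminate water across C-4 and C-5, the aromatizing dehydration that also ends the classical α-aminoketone and cyanamide route to 2-aminoimidazoles. The same acid should hydrolyse the formamidine, so that 12 results directly.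

3. Step 2. What may go wrong:
   - condensation is slow, because the aldehyde is electron-rich and ortho-substituted and the C-5 methylene of creatinine is only weakly acidic;
   - prolonged heating then leads to decomposition or to reaction at the free amino group.

   Fallback (sets out from 2 and comes back at 4): a more acidic methylene partner is used and the amino group is introduced afterwards. Aldehyde 2 is condensed with 1-methyl-2-thiohydantoin (piperidine, EtOH, reflux) to give (Z)-5-[2-(benzyloxy)-3,4-dimethoxybenzylidene]-1-methyl-2-thioxoimidazolidin-4-one F7. S-Methylation (MeI, K2CO3, MeCN) should give (Z)-5-[2-(benzyloxy)-3,4-dimethoxybenzylidene]-1-methyl-2-(methylthio)-1,5-dihydro-4H-imidazol-4-one F8. Ammonia in MeOH (sealed tube, 80 °C) should displace the methylthio group by addition–elimination at C-2, giving 4.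

**Further compounds**

F1 | step 5 | [2-(benzyloxy)-3,4-dimethoxyphenyl](4-iodo-1-methyl-1H-imidazol-5-yl)methanol (racemic) | Cn1cnc(I)c1C(O)c1ccc(OC)c(OC)c1OCc1ccccc1
F2 | step 5 | 5-[2-(benzyloxy)-3,4-dimethoxybenzyl]-4-iodo-1-methyl-1H-imidazole | Cn1cnc(I)c1Cc1ccc(OC)c(OC)c1OCc1ccccc1
F3 | step 5 | {5-[2-(benzyloxy)-3,4-dimethoxybenzyl]-1-methyl-1H-imidazol-4-yl}(4-methoxyphenyl)methanol (racemic) | Cn1cnc(C(O)c2ccc(OC)cc2)c1Cc1ccc(OC)c(OC)c1OCc1ccccc1
F4 | step 5 | 5-[2-(benzyloxy)-3,4-dimethoxybenzyl]-4-(4-methoxybenzyl)-1-methyl-1H-imidazole | Cn1cnc(Cc2ccc(OC)cc2)c1Cc1ccc(OC)c(OC)c1OCc1ccccc1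
F5 | step 5 | 2-azido-5-[2-(benzyloxy)-3,4-dimethoxybenzyl]-4-(4-methoxybenzyl)-1-methyl-1H-imidazole | Cn1c(N=[N+]=[N-])nc(Cc2ccc(OC)cc2)c1Cc1ccc(OC)c(OC)c1OCc1ccccc1
F6 | step 6 | N'-[4-hydroxy-5-(2-hydroxy-3,4-dimethoxybenzyl)-4-(4-methoxybenzyl)-1-methyl-4,5-dihydro-1H-imidazol-2-yl]-N,N-dimethylformimidamide (mixture of diastereomers) | CN1C(N=CN(C)C)=NC(O)(Cc2ccc(OC)cc2)C1Cc1ccc(OC)c(OC)c1O
F7 | step 2 | (Z)-5-[2-(benzyloxy)-3,4-dimethoxybenzylidene]-1-methyl-2-thioxoimidazolidin-4-one | CN1C(=S)NC(=O)/C1=C/c1ccc(OC)c(OC)c1OCc1ccccc1
F8 | step 2 | (Z)-5-[2-(benzyloxy)-3,4-dimethoxybenzylidene]-1-methyl-2-(methylthio)-1,5-dihydro-4H-imidazol-4-one | CN1C(SC)=NC(=O)/C1=C/c1ccc(OC)c(OC)c1OCc1ccccc1
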